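**Plan**

1. Labdane numbering is used: ring A = C1–C5, C10; ring B = C5–C10; side chain C11–C16; C17 is the carbon on C8. The target is (13S)-6β-acetoxy-9α,13-epoxylabdan-16,15-olide with 5α-H, 8α-CH3 and 10β-CH3.
2. Retrosynthetic cuts, last to first: lactone C15–O (oxidative lactonisation of a 15,16-diol); ether O9–C13 (opening of a 13,16-epoxide by the 9-OH); ring B at C6–C7 and C8–C9 together; C9–C11 (alkyllithium + lactone); ring A at C1–C10 and C4–C5 (Diels–Alder).
3. Enabling feature: C6 and C9, the two oxygen-bearing carbons of ring B, stand 1,4 to each other through the C5–C10 bond and flank the C7–C8(–C17) unit. Ring B therefore unzips to a monocyclic 1,4-keto-aldehyde (formyl C6 on C5, ketone C9 on C10) plus methyl acrylate (C7, C8, C17). A C6 ketyl radical adds to C7, and the resulting C8 samarium enolate closes onto the C9 ketone.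
4. Forward order: ring A (cycloaddition) → temporary trans-fused lactone → side chain on C9 → ring B (key step) → C17 methyl and 6β-acetate → tetrahydrofuran ring → γ-lactone ring.
5. Stereochemistry: C5/C10 from a catalytic asymmetric Diels–Alder of an (E)-dienophile; C8 and C9 from the chelated chair aldol of the key step; C6 from α-face hydride delivery to the 6-ketone; C13 from a catalyst-controlled epoxidation followed by invertive ring opening.

Key step: step 9

Remark: the catalyst antipode in step 1 is the one that gives the configuration drawn. The antipode written in step 16 is that expected from the usual facial model to give the drawn configuration; if that model pointed the other way, the mirror-image catalyst would be used with no other change.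

**Route**

Step 1
Reactants: 1 4-methylpenta-1,3-diene; 2 ethyl (E)-2-methyl-4-oxobut-2-enoate
Product: 3 ethyl (1S,6S)-6-formyl-1,5,5-trimethylcyclohex-3-ene-1-carboxylate
Conditions: 1 (3 equiv), 3,3-diphenyl-1-(o-tolyl)tetrahydro-1H,3H-pyrrolo[1,2-c][1,3,2]oxazaborole·HNTf2 (20 mol%, used as whichever enantiomer delivers (1S,6S)-3), CH2Cl2, −78 → −20 °C
Reagents that add atoms: none
Why: Lewis acid-catalysed Diels–Alder reaction in which the boron cation binds the formyl group, so the unsubstituted diene terminus bonds to the β-carbon (future quaternary C10) and the gem-dimethyl terminus to C5, the (E)-geometry of 2 is carried suprafacially into the trans relation of formyl and ester (methyl cis to formyl), and the chiral cation shields one enal face to set the absolute configuration of C5 and C10.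

Step 2
Reactants: 3 ethyl (1S,6S)-6-formyl-1,5,5-trimethylcyclohex-3-ene-1-carboxylate
Product: 5 (3aS,7aS)-4,4,7a-trimethyl-3a,4,7,7a-tetrahydro-2-benzofuran-1(3H)-one, via hydroxy ester 4 (not isolated)
Conditions: NaBH4, EtOH, 0 °C; then TsOH·H2O (cat.), PhMe, 80 °C
Reagents that add atoms: none
Why: Chemoselective borohydride reduction of the aldehyde beside the hindered ester followed by acid-catalysed lactonisation to the trans-fused γ-lactone, which touches no stereocentre and removes the epimerisable formyl group.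

Step 3
Reactants: 5 (3aS,7aS)-4,4,7a-trimethyl-3a,4,7,7a-tetrahydro-2-benzofuran-1(3H)-one
Product: 6 (3aS,7aS)-4,4,7a-trimethylhexahydro-2-benzofuran-1(3H)-one
Conditions: H2 (1 atm), Pd/C (10%), EtOAc, rt
Reagents that add atoms: none
Why: Heterogeneous catalytic hydrogenation of the isolated cis-disubstituted ring alkene, with no new stereocentre formed.

Step 4
Reactants: 7 3-methylbut-3-en-1-ol
Product: 9 3-methylidenepentane-1,5-diol, via dilithio dianion 8 (not isolated)
Conditions: n-BuLi (2.2 equiv), TMEDA, Et2O/hexane, 0 °C → rt; (CH2O)n, −30 °C → rt; H2O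
Reagents that add atoms: paraformaldehyde (as formaldehyde), C=O
Why: Alkoxide-directed allylic lithiation gives a symmetric 2-substituted allyl anion that is hydroxymethylated by formaldehyde, either terminus giving the same 1,1-disubstituted alkene.

Step 5
Reactants: 9 3-methylidenepentane-1,5-diol
Product: 10 5-[(tert-butyldimethylsilyl)oxy]-3-methylidenepentan-1-ol
Conditions: TBSCl (1 equiv), imidazole, 9 (3 equiv), THF/DMF, 0 °C
Reagents that add atoms: tert-butyldimethylsilyl chloride, CC(C)(C)[Si](C)(C)Cl
Why: Statistical monosilylation of a symmetric diol used in excess, the unreacted diol being recovered.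

Step 6
Reactants: 10 5-[(tert-butyldimethylsilyl)oxy]-3-methylidenepentan-1-ol
Product: 11 tert-butyl[(5-iodo-3-methylidenepentyl)oxy]dimethylsilane
Conditions: I2, PPh3, imidazole, CH2Cl2, 0 °C
Reagents that add atoms: iodine, II
Why: Appel-type iodination of the primary alcohol (SN2 at a primary carbon).

Step 7
Reactants: 11 tert-butyl[(5-iodo-3-methylidenepentyl)oxy]dimethylsilane; 6 (3aS,7aS)-4,4,7a-trimethylhexahydro-2-benzofuran-1(3H)-one
Product: 13 6-[(tert-butyldimethylsilyl)oxy]-1-[(1S,2S)-2-(hydroxymethyl)-1,3,3-trimethylcyclohexyl]-4-methylidenehexan-1-one, via alkyllithium 12 (not isolated)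
Conditions: 11, t-BuLi (2.1 equiv), Et2O/pentane, −78 °C; then 6, −78 °C; H2O
Reagents that add atoms: none
Why: Iodine–lithium exchange gives the primary alkyllithium, which adds once to the hindered lactone carbonyl because the tetrahedral lithium lactolate persists at low temperature and collapses to the hydroxy ketone (in equilibrium with its lactol) only on work-up.

Step 8
Reactants: 13 6-[(tert-butyldimethylsilyl)oxy]-1-[(1S,2S)-2-(hydroxymethyl)-1,3,3-trimethylcyclohexyl]-4-methylidenehexan-1-one
Product: 14 (1S,2S)-2-{6-[(tert-butyldimethylsilyl)oxy]-4-methylidenehexanoyl}-2,6,6-trimethylcyclohexane-1-carbaldehyde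
Conditions: Dess–Martin periodinane, NaHCO3, CH2Cl2, 0 °C → rt
Reagents that add atoms: none
Why: Dess–Martin oxidation of the primary alcohol (open-chain tautomer) under buffered conditions, where the C5–H lying between two quaternary carbons should not enolise.

Step 9
Reactants: 14 (1S,2S)-2-{6-[(tert-butyldimethylsilyl)oxy]-4-methylidenehexanoyl}-2,6,6-trimethylcyclohexane-1-carbaldehyde; 15 methyl acrylate
Product: 18 methyl 15-[(tert-butyldimethylsilyl)oxy]-6ξ,9α-dihydroxy-8βH-labd-13(16)-en-17-oate, via samarium ketyl 16 (not isolated), via samarium enolate 17 (not isolated)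
Conditions: SmI2 (2.5 equiv), THF, slow addition of 14 + 15 (1.5 equiv) at −40 °C, then 0 °C, no proton source; pH 7 buffer
Reagents that add atoms: none
Why: Proposed new method: single-electron reduction of the aldehyde (far easier to reduce than the neopentyl C9 ketone) gives the C6 ketyl radical, which adds to C7 of methyl acrylate (Giese addition), and a second electron turns the α-ester radical into the C8 samarium enolate, which attacks the C9 ketone through a closed chair transition state in which trivalent samarium bridges the enolate and ketone oxygens. The closest known reaction type is the SmI2-mediated ketyl–olefin addition/aldol cascade (radical–polar crossover), established for intramolecular radical additions of dialdehydes and for intermolecular ketyl–acrylate couplings, here merged into an intermolecular [4+2] annulation of a 1,4-keto-aldehyde. Ring B is the only ring closed, by a 6-(enolexo)-exo-trig aldol; C8 takes the equatorial ester because the axial position is syn-axial to the C10 methyl and the centre stays epimerisable, C9 takes the axial oxygen cis to the ester in the chelated chair with the larger C11 chain equatorial, and C6 is not controlled and is reset in steps 10 and 11. The step needs ketyl formation at the aldehyde only, acrylate addition faster than pinacol closure (which would give a strained trans-fused cyclobutanediol on the trans-diequatorial ring A) and aldol faster than protonation, the last secured by leaving out any proton source.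

Step 10
Reactants: 18 methyl 15-[(tert-butyldimethylsilyl)oxy]-6ξ,9α-dihydroxy-8βH-labd-13(16)-en-17-oate
Product: 19 methyl 15-[(tert-butyldimethylsilyl)oxy]-9α-hydroxy-6-oxo-8βH-labd-13(16)-en-17-oate
Conditions: Dess–Martin periodinane, NaHCO3, CH2Cl2, rt
Reagents that add atoms: none
Why: Dess–Martin oxidation of the secondary C6 alcohol (both epimers) to a single ketone, the tertiary 9-OH being inert, so that C6 can be set afresh.

Step 11
Reactants: 19 methyl 15-[(tert-butyldimethylsilyl)oxy]-9α-hydroxy-6-oxo-8βH-labd-13(16)-en-17-oate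
Product: 20 15-[(tert-butyldimethylsilyl)oxy]-8βH-labd-13(16)-ene-6β,9α,17-triol
Conditions: LiAlH4, THF, −20 → 0 °C; aqueous NaOH work-up
Reagents that add atoms: none
Why: Hydride reduction of the ester to the primary alcohol and of the C6 ketone from the α-face, the β-face being blocked by the syn-axial methyl groups on C4 and C10, which should give the axial 6β-alcohol.

Step 12
Reactants: 20 15-[(tert-butyldimethylsilyl)oxy]-8βH-labd-13(16)-ene-6β,9α,17-triol
Product: 21 15-[(tert-butyldimethylsilyl)oxy]-6β,9α-dihydroxy-8βH-labd-13(16)-en-17-yl 4-methylbenzenesulfonate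
Conditions: TsCl (1.2 equiv), pyridine, 0 °C
Reagents that add atoms: 4-toluenesulfonyl chloride, Cc1ccc(cc1)S(Cl)(=O)=O
Why: Selective sulfonylation of the primary alcohol, the axial 6β-OH between two syn-axial methyl groups and the tertiary 9-OH being too hindered to react at 0 °C.

Step 13
Reactants: 21 15-[(tert-butyldimethylsilyl)oxy]-6β,9α-dihydroxy-8βH-labd-13(16)-en-17-yl 4-methylbenzenesulfonate
Product: 22 15-[(tert-butyldimethylsilyl)oxy]labd-13(16)-ene-6β,9α-diol
Conditions: LiEt3BH (excess), THF, 0 °C → rt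
Reagents that add atoms: none
Why: Hydride SN2 displacement of the primary tosylate turns C17 into the 8α-methyl group without touching C8.

Step 14
Reactants: 22 15-[(tert-butyldimethylsilyl)oxy]labd-13(16)-ene-6β,9α-diol
Product: 23 6β-acetoxy-15-[(tert-butyldimethylsilyl)oxy]labd-13(16)-en-9α-ol
Conditions: Ac2O, DMAP (cat.), pyridine, rt → 40 °C
Reagents that add atoms: acetic anhydride, CC(=O)OC(C)=O
Why: DMAP-catalysed acylation of the secondary 6β-alcohol, the tertiary 9-hydroxyl remaining free.

Step 15
Reactants: 23 6β-acetoxy-15-[(tert-butyldimethylsilyl)oxy]labd-13(16)-en-9α-ol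
Product: 24 6β-acetoxylabd-13(16)-ene-9α,15-diol
Conditions: HF·pyridine, pyridine/THF, 0 °C → rt
Reagents that add atoms: none
Why: Fluoride-mediated cleavage of the primary silyl ether under buffered conditions that spare the acetate.

Step 16
Reactants: 24 6β-acetoxylabd-13(16)-ene-9α,15-diol
Product: 26 (13S)-6β-acetoxy-9α,13-epoxylabdane-15,16-diol, via epoxy alcohol 25 (not isolated)
Conditions: VO(Oi-Pr)3 (2 mol%), (R,R)-N,N'-(cyclohexane-1,2-diyl)bis(N-hydroxy-2,2-diphenylacetamide) (4 mol%), cumene hydroperoxide, PhMe, 0 °C; then CSA (cat.), CH2Cl2, 0 °C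
Reagents that add atoms: cumene hydroperoxide, CC(C)(OO)c1ccccc1
Why: Hydroxyl-directed catalytic asymmetric epoxidation of the homoallylic alcohol (the primary alcohol binds the chiral vanadium bishydroxamate, which fixes the alkene face and should give the (13R)-epoxide) followed by acid-catalysed 5-exo opening at the tertiary epoxide carbon by the 9-hydroxyl with inversion, which sets C13 as S and releases the C16 hydroxymethyl group.

Step 17
Reactants: 26 (13S)-6β-acetoxy-9α,13-epoxylabdane-15,16-diol
Product: 27 target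
Conditions: TEMPO (20 mol%), PhI(OAc)2 (3 equiv), CH2Cl2, rt
Reagents that add atoms: none
Why: TEMPO/PhI(OAc)2 oxidative lactonisation of the 1,4-diol, in which the unhindered C15 alcohol is oxidised first, the aldehyde is trapped as the five-membered lactol by the neopentyl C16 alcohol and oxidised on, so the carbonyl ends up at C15.

**Compound list**

1 | 4-methylpenta-1,3-diene | C=CC=C(C)C | starting material
2 | ethyl (E)-2-methyl-4-oxobut-2-enoate | CCOC(=O)/C(C)=C/C=O | starting material
3 | ethyl (1S,6S)-6-formyl-1,5,5-trimethylcyclohex-3-ene-1-carboxylate | CCOC(=O)[C@@]1(C)CC=CC(C)(C)[C@@H]1C=O | intermediate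
4 | ethyl (1S,6S)-6-(hydroxymethyl)-1,5,5-trimethylcyclohex-3-ene-1-carboxylate (hydroxy ester) | CCOC(=O)[C@@]1(C)CC=CC(C)(C)[C@@H]1CO | intermediate
5 | (3aS,7aS)-4,4,7a-trimethyl-3a,4,7,7a-tetrahydro-2-benzofuran-1(3H)-one | O=C2[C@@]1(C)CC=CC(C)(C)[C@@H]1CO2 | intermediate
6 | (3aS,7aS)-4,4,7a-trimethylhexahydro-2-benzofuran-1(3H)-one | O=C2[C@@]1(C)CCCC(C)(C)[C@@H]1CO2 | intermediate
7 | 3-methylbut-3-en-1-ol | CC(=C)CCO | starting material
8 | lithium 3-(lithiomethyl)but-3-en-1-olate (dilithio dianion) | [Li]CC(=C)CCO[Li] | intermediate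
9 | 3-methylidenepentane-1,5-diol | OCCC(=C)CCO | intermediate
10 | 5-[(tert-butyldimethylsilyl)oxy]-3-methylidenepentan-1-ol | OCCC(=C)CCO[Si](C)(C)C(C)(C)C | intermediate
11 | tert-butyl[(5-iodo-3-methylidenepentyl)oxy]dimethylsilane | ICCC(=C)CCO[Si](C)(C)C(C)(C)C | intermediate
12 | {5-[(tert-butyldimethylsilyl)oxy]-3-methylidenepentyl}lithium (alkyllithium) | [Li]CCC(=C)CCO[Si](C)(C)C(C)(C)C | intermediate
13 | 6-[(tert-butyldimethylsilyl)oxy]-1-[(1S,2S)-2-(hydroxymethyl)-1,3,3-trimethylcyclohexyl]-4-methylidenehexan-1-one | O=C(CCC(=C)CCO[Si](C)(C)C(C)(C)C)[C@@]1(C)CCCC(C)(C)[C@@H]1CO | intermediate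
14 | (1S,2S)-2-{6-[(tert-butyldimethylsilyl)oxy]-4-methylidenehexanoyl}-2,6,6-trimethylcyclohexane-1-carbaldehyde | O=C(CCC(=C)CCO[Si](C)(C)C(C)(C)C)[C@@]1(C)CCCC(C)(C)[C@@H]1C=O | intermediate
15 | methyl acrylate | C=CC(=O)OC | starting material
16 | samarium ketyl radical of 14 (O-SmI2 on C6, radical at C6) | O=C(CCC(=C)CCO[Si](C)(C)C(C)(C)C)[C@@]1(C)CCCC(C)(C)[C@@H]1[CH]O[Sm](I)I | intermediate
17 | samarium ester enolate of the Giese adduct (C6 O-SmI2, C8=C17 enolate) | O=C(CCC(=C)CCO[Si](C)(C)C(C)(C)C)[C@@]1(C)CCCC(C)(C)[C@@H]1C(O[Sm](I)I)CC=C(OC)O[Sm](I)I | intermediate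
18 | methyl 15-[(tert-butyldimethylsilyl)oxy]-6ξ,9α-dihydroxy-8βH-labd-13(16)-en-17-oate (C6 epimers) | OC1C[C@@H](C(=O)OC)[C@](O)(CCC(=C)CCO[Si](C)(C)C(C)(C)C)[C@@]2(C)CCCC(C)(C)[C@H]12 | intermediate
19 | methyl 15-[(tert-butyldimethylsilyl)oxy]-9α-hydroxy-6-oxo-8βH-labd-13(16)-en-17-oate | O=C1C[C@@H](C(=O)OC)[C@](O)(CCC(=C)CCO[Si](C)(C)C(C)(C)C)[C@@]2(C)CCCC(C)(C)[C@H]12 | intermediate
20 | 15-[(tert-butyldimethylsilyl)oxy]-8βH-labd-13(16)-ene-6β,9α,17-triol | O[C@@H]1C[C@@H](CO)[C@](O)(CCC(=C)CCO[Si](C)(C)C(C)(C)C)[C@@]2(C)CCCC(C)(C)[C@H]12 | intermediate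
21 | 15-[(tert-butyldimethylsilyl)oxy]-6β,9α-dihydroxy-8βH-labd-13(16)-en-17-yl 4-methylbenzenesulfonate | O[C@@H]1C[C@@H](COS(=O)(=O)c3ccc(C)cc3)[C@](O)(CCC(=C)CCO[Si](C)(C)C(C)(C)C)[C@@]2(C)CCCC(C)(C)[C@H]12 | intermediate
22 | 15-[(tert-butyldimethylsilyl)oxy]labd-13(16)-ene-6β,9α-diol (8α-methyl) | O[C@@H]1C[C@@H](C)[C@](O)(CCC(=C)CCO[Si](C)(C)C(C)(C)C)[C@@]2(C)CCCC(C)(C)[C@H]12 | intermediate
23 | 6β-acetoxy-15-[(tert-butyldimethylsilyl)oxy]labd-13(16)-en-9α-ol | CC(=O)O[C@@H]1C[C@@H](C)[C@](O)(CCC(=C)CCO[Si](C)(C)C(C)(C)C)[C@@]2(C)CCCC(C)(C)[C@H]12 | intermediate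
24 | 6β-acetoxylabd-13(16)-ene-9α,15-diol | CC(=O)O[C@@H]1C[C@@H](C)[C@](O)(CCC(=C)CCO)[C@@]2(C)CCCC(C)(C)[C@H]12 | intermediate
25 | (13R)-6β-acetoxy-13,16-epoxylabdane-9α,15-diol (epoxy alcohol) | CC(=O)O[C@@H]1C[C@@H](C)[C@](O)(CC[C@]3(CO3)CCO)[C@@]2(C)CCCC(C)(C)[C@H]12 | intermediate
26 | (13S)-6β-acetoxy-9α,13-epoxylabdane-15,16-diol | CC(=O)O[C@@H]1C[C@@H](C)[C@]2(CC[C@@](CO)(CCO)O2)[C@@]2(C)CCCC(C)(C)[C@H]12 | intermediate
27 | (13S)-6β-acetoxy-9α,13-epoxylabdan-16,15-olide | CC(=O)O[C@@H]1C[C@@H](C)[C@]2(CC[C@]3(COC(=O)C3)O2)[C@@]2(C)CCCC(C)(C)[C@H]12 | target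

**Step count**

Total: 17 steps. Longest linear sequence: 14 steps (steps 1–3 and 7–17).

**Steps most likely to fail**

Step 9. The samarium enolate may be protonated, or the aldolate may revert, before closure onto the hindered neopentyl ketone; pinacol-type reduction may also compete, so that only the open Giese adduct forms. The fallback uses known chemistry and sets out from 14. A Nozaki–Hiyama–Kishi addition of methyl (E)-3-iodoacrylate (CrCl2, NiCl2 cat., DMSO/THF) to the aldehyde gives methyl (E)-4-hydroxy-4-[(1S,2S)-2-{6-[(tert-butyldimethylsilyl)oxy]-4-methylidenehexanoyl}-2,6,6-trimethylcyclohexyl]but-2-enoate F1. Conjugate reduction with [(Ph3P)CuH]6 in toluene generates the copper enolate at C8, which closes onto the C9 ketone (reductive aldol cyclisation). This returns to the route at 18, and C6 is again reset in steps 10 and 11.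

Step 1. The cis-methyl group of the diene disfavours the s-cis conformer, so cycloaddition may be slow, with cationic oligomerisation of the diene and weak enantiofacial discrimination at the β,β-disubstituted enal. The fallback replaces catalyst control by a covalent auxiliary and sets out from 2 and 1. Transesterification of 2 with (−)-menthol (Ti(Oi-Pr)4 cat., toluene, ethanol distilled off) gives (1R,2S,5R)-menthyl (E)-2-methyl-4-oxobut-2-enoate F2. Cycloaddition with 1 promoted by stoichiometric EtAlCl2 gives menthyl (1S,6S)-6-formyl-1,5,5-trimethylcyclohex-3-ene-1-carboxylate F3 together with its (1R,6R)-ring diastereomer F4, and the two are separated by chromatography or crystallisation. NaBH4 reduction of F3 to menthyl (1S,6S)-6-(hydroxymethyl)-1,5,5-trimethylcyclohex-3-ene-1-carboxylate F5 and lactonisation with NaH in THF, with loss of menthol, return to the route at 5.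

Step 16. The catalyst-controlled face selectivity at the remote 1,1-disubstituted alkene may be eroded by competing epoxidation directed by the tertiary 9-hydroxyl or by background oxidation, and the C15 hydroxyl may attack the epoxide in a 5-endo sense. The fallback moves the stereocontrol to substrate direction and sets out from 23, in which C15 is still silylated. Epoxidation with VO(acac)2 and t-BuOOH, directed by the 9-hydroxyl through a chair-like vanadate, followed by AcOH-promoted 5-exo opening, gives (13S)-6β-acetoxy-15-[(tert-butyldimethylsilyl)oxy]-9α,13-epoxylabdan-16-ol F6; any 13-epimer is removed at this stage. Desilylation with HF·pyridine returns to the route at 26.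

Further compounds
F1 | step 9 | methyl (E)-4-hydroxy-4-[(1S,2S)-2-{6-[(tert-butyldimethylsilyl)oxy]-4-methylidenehexanoyl}-2,6,6-trimethylcyclohexyl]but-2-enoate | O=C(CCC(=C)CCO[Si](C)(C)C(C)(C)C)[C@@]1(C)CCCC(C)(C)[C@@H]1C(O)/C=C/C(=O)OC
F2 | step 1 | (1R,2S,5R)-menthyl (E)-2-methyl-4-oxobut-2-enoate | CC(C)[C@@H]1CC[C@@H](C)C[C@H]1OC(=O)/C(C)=C/C=O
F3 | step 1 | (1R,2S,5R)-menthyl (1S,6S)-6-formyl-1,5,5-trimethylcyclohex-3-ene-1-carboxylate | CC(C)[C@@H]1CC[C@@H](C)C[C@H]1OC(=O)[C@@]2(C)CC=CC(C)(C)[C@@H]2C=O
F4 | step 1 | (1R,2S,5R)-menthyl (1R,6R)-6-formyl-1,5,5-trimethylcyclohex-3-ene-1-carboxylate | CC(C)[C@@H]1CC[C@@H](C)C[C@H]1OC(=O)[C@]2(C)CC=CC(C)(C)[C@H]2C=O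
F5 | step 1 | (1R,2S,5R)-menthyl (1S,6S)-6-(hydroxymethyl)-1,5,5-trimethylcyclohex-3-ene-1-carboxylate | CC(C)[C@@H]1CC[C@@H](C)C[C@H]1OC(=O)[C@@]2(C)CC=CC(C)(C)[C@@H]2CO
F6 | step 16 | (13S)-6β-acetoxy-15-[(tert-butyldimethylsilyl)oxy]-9α,13-epoxylabdan-16-ol | CC(=O)O[C@@H]1C[C@@H](C)[C@]2(CC[C@@](CO)(CCO[Si](C)(C)C(C)(C)C)O2)[C@@]2(C)CCCC(C)(C)[C@H]12
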